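The south-west run slows almost to a stop with 42.3% of its substrate unused at 40.0 h, so in a repeat I watch how the consumed substrate divides, not how fast it goes.

| flask | substrate | partner | temperature | remark | time |
|---|---|---|---|---|---|
| south-west | 14 mM | 30 mM | 54 °C | run made earlier |  |
| south-east | 22 mM | 30 mM | 62 °C | run made earlier |  |
| oak | 10 mM | 30.0 mM | 65 °C |  | 2.5 d |
| elm | 10 mM | 30.0 mM | 50 °C |  | 2.5 d |

| run | time / h | target / % | substrate / % |
|---|---|---|---|
| south-west | 2.00 | 7.3 | 78.7 |
| south-west | 6.00 | 15.7 | 60.1 |
| south-west | 10.0 | 19.8 | 52.5 |
| south-west | 15.0 | 22.9 | 48.4 |
| south-west | 20.0 | 24.6 | 45.6 |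
| south-west | 30.0 | 26.2 | 42.2 |
| south-west | 40.0 | 27.7 | 42.3 |
| south-east | 3.00 | 15.0 | 68.9 |
| south-east | 6.00 | 19.9 | 60.9 |
| south-east | 8.00 | 21.7 | 59.1 |
| south-east | 12.0 | 22.9 | 57.3 |
| south-east | 15.0 | 24.1 | 56.0 |
| south-east | 20.0 | 24.6 | 55.6 |

(scatter of a reading: 0.3 percentage points)

- the analysis behind the earlier runs scatters by 0.3 percentage points, standard deviation

1. which of the two there is more of at the end, oak (side product / target)
2. which of the two there is more of at the end, elm (side product / target)
3. target at the end, in percent of the substrate charged, oak
4. target at the end, in percent of the substrate charged, elm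

Two amounts matter: the target, and the side product, which I read as the fraction of the charge that is neither substrate nor target. At its last reading the south-west run at 54 °C gives 0.923, and this ratio of target to side product at the end of a run, the overall selectivity, is what I carry as the split. The south-east run at 62 °C gives 1.24. All four flasks get the same partner charge, but the two runs differ in substrate too, so reading this rise as an effect of temperature is my assumption. On it, oak lies beyond the south-east run and its split stands above one, while elm lies below the south-west run and its split stands under one.

I go round once more. At 2.00 h the south-west split is 0.521, so it climbs during that run. If elm, the cooler flask, stops short, its split sits lower still, and my answer for elm stands.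

The forecast names target for oak and side product for elm, with target at 26.5% and 29.2%, on the ground that the plateau constants show “Both fall with temperature, the side product faster”.

Oak gives 29.8% target and 23.7% side product, a split of 1.26. Elm gives 29.0% and 38.3%, a split of 0.757.

    partner → decomposed reagent (k = 0.0410 /h, Ea = 97.0 kJ/mol)
    partner → decomposition product (k = 1.50 × 10⁻⁴ /h, Ea = 115 kJ/mol)
    substrate + 2 partner → side product (k = 98.0 /M²/h, Ea = 46.0 kJ/mol)
    substrate + partner → target (k = 1.20 /M/h, Ea = 75.0 kJ/mol)
    (constants at 50 °C)

In elm, removing the step that makes side product lifts target from 29.0% to 49.5% and turns the answer. That is the largest single effect shown there, though not the main reason. This step takes two partner, so I check the split on a flask like oak but charged with 18 mM of partner. It ends with 22.4% target and 10.3% side product, a split of 2.17, higher than the 1.26 of oak.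

The numbers in the tables come from a simulation from invented constants, and the scatter is random.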